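**Plan**
- Locants: lactone O1, C2 (C=O), C3, C4, C5; C7 is the benzylic CH2 on C3 and C7' the carbinol carbon on C4.
- Enabling feature: in the lactone ring, C2 is a single carbon held between O1 and C3, and O1–C5–C4–C3 becomes an allylic alcohol once C3=C4 is an alkene, so C2 can be delivered as CO.
- Retrosynthetic cuts, in order: C2–C3 and C2–O1 (CO), C4–C5 (hydroxymethyl on an alkenyl iodide), C4–C7' (alkynylation of veratraldehyde), C3–C7 (benzyl–ethynyl coupling).
- Forward: the chain is joined C7–C3 first, then C4–C7'; syn hydrostannation/iodination, silylation and hydroxymethylation give the Z-allylic alcohol; the lactone, the only ring formed, closes in the carbonylation; two deprotections finish.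
- Stereochemistry: C7' comes from the chiral zinc catalyst (R in the open-chain compounds, S in the lactones through a change of CIP ranking only). C4 comes from the C7' centre through 1,3-allylic strain during hydropalladation. C3 comes from syn addition of hydrogen and acyl to the Z alkene, which gives the trans lactone.

Key step: step 7

Assumption: (S,S)-ProPhenol is taken as the ligand antipode that delivers the alkynylzinc to the Si face of veratraldehyde (R carbinol); if the sense is the opposite, the (R,R) ligand is used and nothing else changes.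

**Step 1**
Reactants: 1 4-(benzyloxy)-3-methoxybenzyl alcohol
Product: 2 4-(benzyloxy)-3-methoxybenzyl bromide
Conditions: PBr3, Et2O, 0 °C
Reagents that add atoms: phosphorus tribromide, BrP(Br)Br
Why: Bromination of a benzylic alcohol with PBr3 proceeds by SN2 displacement of the phosphite ester and leaves the aryl benzyl ether untouched.

**Step 2**
Reactants: 2 4-(benzyloxy)-3-methoxybenzyl bromide; 3 ethynylmagnesium bromide
Product: 4 1-(benzyloxy)-2-methoxy-4-(prop-2-yn-1-yl)benzene
Conditions: 3 (excess, 0.5 M in THF), CuCl (10 mol %), THF, 0 → 50 °C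
Reagents that add atoms: none
Why: Copper-catalysed sp3–sp coupling of a benzylic bromide with an alkynyl Grignard reagent should give the 3-arylpropyne directly, with excess Grignard reagent and a mild temperature limiting double alkylation and alkyne-to-allene isomerisation.

**Step 3**
Reactants: 4 1-(benzyloxy)-2-methoxy-4-(prop-2-yn-1-yl)benzene; 5 veratraldehyde
Product: 7 (R)-4-[4-(benzyloxy)-3-methoxyphenyl]-1-(3,4-dimethoxyphenyl)but-2-yn-1-ol, via alkynyl(methyl)zinc 6 (not isolated)
Conditions: Me2Zn, (S,S)-ProPhenol (20 mol %), Ph3P=O (40 mol %), toluene, 0 → 4 °C; aq NH4Cl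
Reagents that add atoms: dimethylzinc, C[Zn]C (zinc and one methyl are in 6; none of its atoms remain in 7)
Why: Catalytic asymmetric alkynylation of an aromatic aldehyde by the dinuclear zinc–ProPhenol complex, which holds aldehyde and alkynylzinc on neighbouring zinc centres and should deliver the alkynyl group to the Si face, setting the C7' carbinol as R.

**Step 4**
Reactants: 7 (R)-4-[4-(benzyloxy)-3-methoxyphenyl]-1-(3,4-dimethoxyphenyl)but-2-yn-1-ol
Product: 9 (1R,2E)-4-[4-(benzyloxy)-3-methoxyphenyl]-1-(3,4-dimethoxyphenyl)-2-iodobut-2-en-1-ol, via vinylstannane 8 (not isolated)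
Conditions: Bu3SnH (slow addition), PdCl2(PPh3)2 (3 mol %), THF, 0 °C → rt; then I2, CH2Cl2, 0 °C
Reagents that add atoms: tributyltin hydride, CCCC[SnH](CCCC)CCCC (tin in 8); iodine, II
Why: Palladium-catalysed hydrostannation (Sn–H oxidative addition to zerovalent palladium, syn hydropalladation, reductive elimination) should place tin on the alkyne carbon next to the carbinol and hydrogen on the distal carbon, directed by the inductive pull and coordination of the propargylic hydroxyl, and iododestannylation then exchanges tin for iodine with retention to give the E iodide.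

**Step 5**
Reactants: 9 (1R,2E)-4-[4-(benzyloxy)-3-methoxyphenyl]-1-(3,4-dimethoxyphenyl)-2-iodobut-2-en-1-ol
Product: 10 tert-butyl{[(1R,2E)-4-[4-(benzyloxy)-3-methoxyphenyl]-1-(3,4-dimethoxyphenyl)-2-iodobut-2-en-1-yl]oxy}dimethylsilane
Conditions: TBSCl, imidazole, DMF, rt
Reagents that add atoms: tert-butyldimethylsilyl chloride, CC(C)(C)[Si](C)(C)Cl
Why: Standard silylation of a secondary alcohol, which blocks the C7' oxygen so that only the C5 hydroxyl can later capture the acyl palladium and which does not touch the stereocentre.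

**Step 6**
Reactants: 10 tert-butyl{[(1R,2E)-4-[4-(benzyloxy)-3-methoxyphenyl]-1-(3,4-dimethoxyphenyl)-2-iodobut-2-en-1-yl]oxy}dimethylsilane; 11 (tributylstannyl)methanol
Product: 12 (Z)-4-[4-(benzyloxy)-3-methoxyphenyl]-2-[(R)-(tert-butyldimethylsilyloxy)(3,4-dimethoxyphenyl)methyl]but-2-en-1-ol
Conditions: Pd(PPh3)4 (10 mol %), dioxane, 90 °C
Reagents that add atoms: none
Why: Stille coupling in which the stannane transfers its α-hydroxymethyl group in preference to butyl, and in which oxidative addition and reductive elimination retain the alkene geometry, so the new C5 ends trans to the C7 methylene (Z alkene).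

**Step 7**
Reactants: 12 (Z)-4-[4-(benzyloxy)-3-methoxyphenyl]-2-[(R)-(tert-butyldimethylsilyloxy)(3,4-dimethoxyphenyl)methyl]but-2-en-1-ol; 13 carbon monoxide
Product: 14 (3R,4R)-3-[4-(benzyloxy)-3-methoxybenzyl]-4-[(S)-(tert-butyldimethylsilyloxy)(3,4-dimethoxyphenyl)methyl]dihydrofuran-2(3H)-one
Conditions: Pd2(dba)3·CHCl3 (2.5 mol %), dppb (10 mol %), CO/H2 (1:1, 55 atm), CH2Cl2, 100 °C
Reagents that add atoms: none
Why: A palladium hydride formed from the zerovalent palladium–dppb complex under CO/H2 adds across C3=C4 with hydrogen to the fully substituted C4 and palladium to C3, CO inserts into the C3–Pd bond, and the C5 hydroxyl attacks the acyl palladium to release the lactone and return the hydride, so that C2–C3 and C2–O1 form in one operation. The closest known reaction type is the palladium/diphosphine-catalysed cyclocarbonylation of β,γ-disubstituted allylic alcohols to α,β-disubstituted γ-butyrolactones. The lactone, the only ring closed, forms by 5-exo-trig attack of O1 on the acyl carbon C2 (equivalently C–O reductive elimination from a six-membered oxapalladacycle). C4 is controlled by the C7' centre: 1,3-allylic strain with the cis C7 methylene keeps the C7'–H bond in the alkene plane, the aryl ring then covers one face, and the hydride should enter anti to it on the silyloxy side, which gives 4R; C3 follows from C4 because hydrogen and the acyl carbon add syn, which on the Z alkene places the two side chains trans (3R). The step needs palladium at C3 and not at C4, which the five- versus four-membered ring alternative and the reluctance of palladium to bind a fully substituted carbon should secure, and it needs acyl capture by O1 alone, which the silyl ether on the C7' oxygen secures.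

**Step 8**
Reactants: 14 (3R,4R)-3-[4-(benzyloxy)-3-methoxybenzyl]-4-[(S)-(tert-butyldimethylsilyloxy)(3,4-dimethoxyphenyl)methyl]dihydrofuran-2(3H)-one
Product: 15 (3R,4R)-4-[(S)-(tert-butyldimethylsilyloxy)(3,4-dimethoxyphenyl)methyl]-3-(4-hydroxy-3-methoxybenzyl)dihydrofuran-2(3H)-one
Conditions: H2 (1 atm), Pd/C (10 wt %), EtOAc, rt
Reagents that add atoms: none
Why: Hydrogenolysis of the aryl benzyl ether over Pd/C in a non-protic solvent, under which the lactone and the bulky benzylic silyl ether should persist and no stereocentre is affected.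

**Step 9**
Reactants: 15 (3R,4R)-4-[(S)-(tert-butyldimethylsilyloxy)(3,4-dimethoxyphenyl)methyl]-3-(4-hydroxy-3-methoxybenzyl)dihydrofuran-2(3H)-one
Product: 16 (3R,4R)-4-[(S)-(3,4-dimethoxyphenyl)(hydroxy)methyl]-3-(4-hydroxy-3-methoxybenzyl)dihydrofuran-2(3H)-one
Conditions: TBAF, AcOH (1:1), THF, 0 °C → rt
Reagents that add atoms: none
Why: Fluoride-mediated cleavage of the silyl ether, buffered with acetic acid so that the freed C7' alkoxide neither translactonises onto C2 nor epimerises C3.

**Compound list**
1 | 4-(benzyloxy)-3-methoxybenzyl alcohol | COc1cc(CO)ccc1OCc1ccccc1 | starting material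
2 | 4-(benzyloxy)-3-methoxybenzyl bromide | COc1cc(CBr)ccc1OCc1ccccc1 | intermediate
3 | ethynylmagnesium bromide | C#C[Mg]Br | starting material
4 | 1-(benzyloxy)-2-methoxy-4-(prop-2-yn-1-yl)benzene | COc1cc(CC#C)ccc1OCc1ccccc1 | intermediate
5 | veratraldehyde (3,4-dimethoxybenzaldehyde) | COc1ccc(C=O)cc1OC | starting material
6 | {3-[4-(benzyloxy)-3-methoxyphenyl]prop-1-yn-1-yl}(methyl)zinc | C[Zn]C#CCc1ccc(OCc2ccccc2)c(OC)c1 | intermediate (not isolated)
7 | (R)-4-[4-(benzyloxy)-3-methoxyphenyl]-1-(3,4-dimethoxyphenyl)but-2-yn-1-ol | COc1cc(CC#C[C@H](O)c2ccc(OC)c(OC)c2)ccc1OCc1ccccc1 | intermediate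
8 | (1R,2E)-4-[4-(benzyloxy)-3-methoxyphenyl]-1-(3,4-dimethoxyphenyl)-2-(tributylstannyl)but-2-en-1-ol | CCCC[Sn](CCCC)(CCCC)/C(=C/Cc1ccc(OCc2ccccc2)c(OC)c1)[C@H](O)c1ccc(OC)c(OC)c1 | intermediate (not isolated)
9 | (1R,2E)-4-[4-(benzyloxy)-3-methoxyphenyl]-1-(3,4-dimethoxyphenyl)-2-iodobut-2-en-1-ol | I/C(=C/Cc1ccc(OCc2ccccc2)c(OC)c1)[C@H](O)c1ccc(OC)c(OC)c1 | intermediate
10 | tert-butyl{[(1R,2E)-4-[4-(benzyloxy)-3-methoxyphenyl]-1-(3,4-dimethoxyphenyl)-2-iodobut-2-en-1-yl]oxy}dimethylsilane | I/C(=C/Cc1ccc(OCc2ccccc2)c(OC)c1)[C@H](O[Si](C)(C)C(C)(C)C)c1ccc(OC)c(OC)c1 | intermediate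
11 | (tributylstannyl)methanol | CCCC[Sn](CO)(CCCC)CCCC | starting material
12 | (Z)-4-[4-(benzyloxy)-3-methoxyphenyl]-2-[(R)-(tert-butyldimethylsilyloxy)(3,4-dimethoxyphenyl)methyl]but-2-en-1-ol | OC/C(=C/Cc1ccc(OCc2ccccc2)c(OC)c1)[C@H](O[Si](C)(C)C(C)(C)C)c1ccc(OC)c(OC)c1 | intermediate
13 | carbon monoxide | [C-]#[O+] | starting material
14 | (3R,4R)-3-[4-(benzyloxy)-3-methoxybenzyl]-4-[(S)-(tert-butyldimethylsilyloxy)(3,4-dimethoxyphenyl)methyl]dihydrofuran-2(3H)-one | COc1cc(C[C@H]2C(=O)OC[C@@H]2[C@H](O[Si](C)(C)C(C)(C)C)c2ccc(OC)c(OC)c2)ccc1OCc1ccccc1 | intermediate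
15 | (3R,4R)-4-[(S)-(tert-butyldimethylsilyloxy)(3,4-dimethoxyphenyl)methyl]-3-(4-hydroxy-3-methoxybenzyl)dihydrofuran-2(3H)-one | COc1cc(C[C@H]2C(=O)OC[C@@H]2[C@H](O[Si](C)(C)C(C)(C)C)c2ccc(OC)c(OC)c2)ccc1O | intermediate
16 | (3R,4R)-4-[(S)-(3,4-dimethoxyphenyl)(hydroxy)methyl]-3-(4-hydroxy-3-methoxybenzyl)dihydrofuran-2(3H)-one | COc1cc(C[C@H]2C(=O)OC[C@@H]2[C@H](O)c2ccc(OC)c(OC)c2)ccc1O | target

**Step count**
Total steps: 9. Longest linear sequence: 9 steps (1 → 16); compounds 3, 5, 11 and 13 enter as purchased reagents.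

**Steps most likely to fail**

1. Step 7. Face selection at C4 may be weak, because the silyloxy group and the aryl ring compete as the shielding element. The C3–palladium alkyl may also undergo β-hydride elimination toward C7 faster than CO insertion, which would move the double bond into conjugation with the arene. A matched chiral diphosphine in place of dppb would be the first adjustment within the step, and any cis lactone could be equilibrated at C3 with DBU. The fallback sets out from 12 and replaces the direct lactonisation by hydroformylation and a separate oxidation. Rhodium-catalysed hydroformylation (Rh(acac)(CO)2, tris(2,4-di-tert-butylphenyl) phosphite, CO/H2, toluene, 80 °C) should place the formyl group on C3, where the C5 hydroxyl captures it to give (3R,4R)-3-[4-(benzyloxy)-3-methoxybenzyl]-4-[(S)-(tert-butyldimethylsilyloxy)(3,4-dimethoxyphenyl)methyl]tetrahydrofuran-2-ol F1 as an anomeric mixture. Oxidation of this lactol (TEMPO, PhI(OAc)2, CH2Cl2, rt) returns to the route at 14.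

2. Step 4. Tin may be delivered in part to the distal alkyne carbon, because the bulky carbinol carbon disfavours the proximal position, and this would give a regioisomeric iodide. The fallback sets out from 7 and uses alkoxide-directed hydromagnesiation in place of hydrostannation. Treatment with i-BuMgBr and Cp2TiCl2 (10 mol %) in Et2O at rt should add hydrogen and magnesium syn, with magnesium held on the proximal carbon by the magnesium alkoxide, to give the bromomagnesium alkoxide of (1R,2E)-4-[4-(benzyloxy)-3-methoxyphenyl]-2-(bromomagnesio)-1-(3,4-dimethoxyphenyl)but-2-en-1-ol F2. Quenching with I2 returns to the route at 9.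

3. Step 6. Transfer of the hydroxymethyl group to the hindered alkenylpalladium iodide may be slow, and protodeiodination or butyl transfer could then take over. The fallback sets out from 10 and builds C5 by carbonylation and reduction. Methoxycarbonylation (Pd(OAc)2, PPh3, CO 1 atm, MeOH, Et3N, DMF, 60 °C) should give methyl (E)-4-[4-(benzyloxy)-3-methoxyphenyl]-2-[(R)-(tert-butyldimethylsilyloxy)(3,4-dimethoxyphenyl)methyl]but-2-enoate F3. Reduction with i-Bu2AlH (CH2Cl2, −78 °C) returns to the route at 12.

**Further compounds**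
F1 | step 7 | (3R,4R)-3-[4-(benzyloxy)-3-methoxybenzyl]-4-[(S)-(tert-butyldimethylsilyloxy)(3,4-dimethoxyphenyl)methyl]tetrahydrofuran-2-ol (anomeric mixture) | COc1cc(C[C@H]2C(O)OC[C@@H]2[C@H](O[Si](C)(C)C(C)(C)C)c2ccc(OC)c(OC)c2)ccc1OCc1ccccc1
F2 | step 4 | bromomagnesium alkoxide of (1R,2E)-4-[4-(benzyloxy)-3-methoxyphenyl]-2-(bromomagnesio)-1-(3,4-dimethoxyphenyl)but-2-en-1-ol | Br[Mg]/C(=C/Cc1ccc(OCc2ccccc2)c(OC)c1)[C@H](O[Mg]Br)c1ccc(OC)c(OC)c1
F3 | step 6 | methyl (E)-4-[4-(benzyloxy)-3-methoxyphenyl]-2-[(R)-(tert-butyldimethylsilyloxy)(3,4-dimethoxyphenyl)methyl]but-2-enoate | COC(=O)/C(=C/Cc1ccc(OCc2ccccc2)c(OC)c1)[C@H](O[Si](C)(C)C(C)(C)C)c1ccc(OC)c(OC)c1
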